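Remark on the chemistry (assumption): the (S,S)-configured diazaborolidine bromide used in step 5 is taken to select the enolate face that leads to the (5R,10R) acid 9. The (R,R) reagent is equally accessible and would replace it, with nothing else changed, if the sense of induction on this dienolate proved to be the opposite.

Numbering used throughout: C10 is the quaternary ring carbon (methyl C14, vinyl C1=C2); C9 is the ring CH2; C8 carries the acyloxy group; C7 carries C11(=C13H2)–C12; C6 carries the lactone oxygen; C5 carries C4(=C3H2)–C15; C1'–C3' are the carbons of the acyl group.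

## Analysis of the target

The target (32) is an elemane-type sesquiterpenoid ester built on one cyclohexane ring (C5–C10). An α-methylene-γ-butyrolactone is trans-fused across C6–C7 (C12 carbonyl, C11=C13 methylene). O8 is esterified with (R)-3-hydroxy-2-methylpropanoic acid, C5 carries a 3-hydroxyprop-1-en-2-yl group, and C10 is quaternary. The ring holds five contiguous stereocentres, (5R,6R,7R,8S,10R). C4, O6, C11 and O8 alternate above and below the ring and are all equatorial in one chair, while at C10 the methyl is equatorial and the vinyl axial, cis to the C5 side chain, so the ring has the C10-epimeric form of the usual elemane pattern. The sixth centre, C2' of the acyl group, is remote from the ring and must come in with the acid. The sensitive groups are the α-methylene lactone (a Michael acceptor that tolerates neither strong nucleophiles nor bases), the β-hydroxy ester side chain (elimination, α-epimerisation, acyl migration) and the allylic alcohol at C15; in addition the oxygens at C8, C15 and C3' must end up differentiated as ester, alcohol and alcohol. The synthesis is hard because the vicinal quaternary/tertiary pair C10/C5 has to be set in the absolute sense and C6, C7 and C8 then set relative to it, without exposing the methylene lactone to the chemistry that builds the ring. The route rests on the C7–C8 bond. C8 bears oxygen and C7 bears the 2-propenyl-type unit C11(=C13)C12 trans to it, which is the pattern an aldehyde at C8 leaves when it undergoes an ene reaction with a C7=C11 alkene; forming C7–C8 therefore closes the ring, sets both centres and makes the exocyclic methylene of the later lactone in one step.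

## Retrosynthetic reasoning

**Lactone and protecting groups.** The last operation on 32 only removes the two tert-butyldiphenylsilyl groups of 31 (O15 and O3'). These are kept to the end because a free allylic C15 alcohol would not survive the oxidation that makes the lactone. In 31 the acyl C12–O6 bond is cut, which leads to the 2-methylene-1,4-diol 28. The forward reaction oxidises only the allylic primary alcohol at C12; the lactol then closes and is oxidised further. The methylene lactone therefore exists only in the last two steps. Diol 28 comes from the bis(triethylsilyl) ether 27 by acid-catalysed methanolysis, which leaves the bulkier silyl groups in place.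

**Ester at O8.** The O8–C1' bond of 27 is cut to give cyclohexanol 23 and acid 26. Cutting here keeps the epimerisable C2' centre out of the whole ring construction. Acid 26 is made from hydroxy ester 24 by silylation (25) and hydrolysis.

**C15.** The C15 carbinol of 23 is traced through diol 22 to the tert-butyl ester of 21. The ester is not a detour: it makes the C4=C3 alkene electron-poor during ring closure and is reduced immediately afterwards.

**Key disconnection, C7–C8.** Cyclohexanol 21 is opened between C7 and C8 to the acyclic aldehyde 20, in which C8 is a free aldehyde and C7=C11 is a (Z)-trisubstituted alkene with C13 as a methyl group. No other ring bond has an oxygen on one carbon and a 2-propenyl unit on the next, and this cut removes two stereocentres and the ring at once. The forward reaction must form C7–C8 on one alkene face, put O8 equatorial, and take the hydrogen from C13 and not from C12.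

**C6–C7.** Aldehyde 20 is reached from 18 by oxidative removal of the benzylic ether (19) and oxidation. Ether 18 is the silyl ether of allylic alcohol 17, whose C6–C7 bond is cut to give aldehyde 11 and the (Z)-alkenyl iodide 15. This is the convergent cut: the alkene geometry is fixed beforehand in 15, and C6 is formed next to the existing C5 centre. The forward coupling has to be chemoselective for an aldehyde beside an acrylate ester and must not be basic, since C5 of 11 is both α to the aldehyde and allylic.

**C5–C10.** Aldehyde 11 comes from acid 9 through acid chloride 10, without passing through a free C6 alcohol. The C5–C10 bond of 9 is cut by a sigmatropic transform to the allylic itaconate diester 7, rearranging through ketene acetal 8. This is the only cut that makes the quaternary/tertiary pair in one step from an achiral, readily assembled ester, and it leaves the vinyl group directly on C10. The forward reaction must control the enolate geometry (relative configuration) and the enolate face (absolute configuration).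

**Building blocks.** Diester 7 comes from half ester 6 by tert-butyl esterification, and 6 from allylic alcohol 4 and anhydride 5. Alcohol 4 is obtained from the protected alkynol 2 (from 1) by methyl-metalation and hydroxymethylation through alane 3. Iodide 15 is the silyl ether of 14, obtained from 12 by anti-carbometalation through 13.

## Alternatives that were turned down

**Alternative 1:** The C10–C1 and C5–C4 bonds are cut together, which leads back to a preformed ring, (S)-5-(tert-butyldimethylsilyloxy)-3-methylcyclohex-2-enone A1, and the silyl propargyl ether A2. In the forward direction irradiation adds the alkyne across the C5=C10 enone bond to give the cis-fused cyclobutene A3; later ethenolysis of the cyclobutene would release the C10 vinyl group and the C4 methylene.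
- For it: the cis relation between the vinyl group and the C5 side chain, which is the distinctive feature of this target, is enforced by the ring fusion and not by a transition-state preference. The quaternary centre needs no chiral reagent, and the carbocycle and the C8 oxygen are present from the start. On the C5/C10 problem this plan is stronger than the chosen one.
- Against it: the orientation of an unsymmetrical alkyne in enone photocycloadditions is not reliably controlled. The C8 silyloxy group is separated from C10 by a CH2 and gives only a weak facial bias. The cyclobutenyl ketone A3 absorbs light itself and can rearrange. After the key step C7 is still an unsubstituted CH2, so the C11–C13 unit, the C6 oxygen and the trans,trans relationships at C6–C8 would have to be installed on the ring by enolate chemistry and ketone reduction, each with its own stereochemical problem.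
- Comparison: the chosen route pays for C5/C10 with a reagent-controlled rearrangement, but in return it forms C7, C8 and the lactone methylene in the ring-closing step and needs no enolate chemistry on the ring.

**Alternative 2:** The C6–C7 bond and the lactone acyl–O6 bond are cut, which gives the acyclic aldehyde A4 carrying a 2-(bromomethyl)enoate. In the forward direction CrCl2 generates an allylchromium species that adds through C7 to the C6 aldehyde, and the resulting alkoxide closes onto the ester to give A5.
- For it: the ring, C6, C7 and the complete methylene lactone form in one step, and the endgame is some three to four steps shorter because no oxidative lactonisation and no adjustment at C12 are needed. On step economy after ring closure this plan is stronger.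
- Against it: A4 must already carry C5, C10 and C8, so the C8 ether needs its own asymmetric step, whereas the ene closure creates C8. The target needs a trans ring fusion, and intermolecular additions of such ester-substituted allylchromium reagents typically give cis-disubstituted lactones, so the required sense is not secured by a simple model. The C6 aldehyde of A4 is epimerisable at C5 and has to survive a slow intramolecular closure, whereas the analogous aldehyde 11 is consumed in a fast intermolecular coupling.
- Comparison: the chosen route has a longer endgame but a ring closure whose stereochemical outcome follows from a well-understood chair.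

**Alternative 3:** The C8=C9 bond is cut by a metathesis transform, which gives lactone A6. In A6, C5, C6 and C7 are already in place, C10 carries a methyl and two vinyl groups, and C7 carries a silyl enol ether. The second-generation Grubbs catalyst would join one vinyl group to the enol ether and give A7.
- For it: C10 becomes stereogenic only through the choice between two identical groups, so no enantioselective construction of the quaternary centre is needed, and the lactone is a rigid template. On this point the plan is stronger than the chosen one.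
- Against it: the choice between the two vinyl groups depends on whether methyl or the remaining vinyl ends up axial, and these two groups have nearly the same steric demand; the target needs the less obvious outcome (vinyl axial). The closure forms a trisubstituted silyl enol ether next to a quaternary carbon, which is demanding for this catalyst. Afterwards the C8 ketone must be reduced to the equatorial alcohol, and the methylene at C11 must be added by enolate chemistry on a lactone that has an oxygen β to the enolate carbon.
- Comparison: the chosen route sets C10 with a chair-controlled rearrangement that discriminates methyl from a much larger chain, and it delivers the C8 configuration and the methylene without later enolate chemistry.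

Key step: step 13

## Route

Step 1
Reactants: 1 but-3-yn-1-ol
Product: 2 1-(but-3-yn-1-yloxymethyl)-4-methoxybenzene
Conditions: NaH, 4-methoxybenzyl chloride, Bu4NI (cat.), THF, 0 °C → rt
Reagents that add atoms: 4-methoxybenzyl chloride COc1ccc(CCl)cc1
Why: Williamson etherification of the primary alkoxide; the 4-methoxybenzyl ether should tolerate the aluminium, boron and chromium reagents ahead and is later removed oxidatively without touching silyl ethers.

Step 2
Reactants: 2 1-(but-3-yn-1-yloxymethyl)-4-methoxybenzene
Product: 4 (2E)-5-(4-methoxybenzyloxy)-3-methylpent-2-en-1-ol, via alkenyldimethylalane 3 (not isolated)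
Conditions: Me3Al, Cp2ZrCl2 (cat.), CH2Cl2, 0 °C → rt; then n-BuLi, (CH2O)n, THF, −78 °C → rt
Reagents that add atoms: trimethylaluminium C[Al](C)C; formaldehyde (as paraformaldehyde) C=O
Why: Negishi zirconium-catalysed carboalumination adds methyl and aluminium syn across the alkyne with the metal at the terminus, and the derived aluminate is hydroxymethylated with retention, so the (E)-alkene carrying the future C14 methyl on C10 results.

Step 3
Reactants: 4 (2E)-5-(4-methoxybenzyloxy)-3-methylpent-2-en-1-ol; 5 itaconic anhydride
Product: 6 2-methylidene-4-oxo-4-[(2E)-5-(4-methoxybenzyloxy)-3-methylpent-2-enyloxy]butanoic acid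
Conditions: toluene, 80 °C
Reagents that add atoms: none
Why: Alcoholysis of the unsymmetrical anhydride at the carbonyl next to the CH2 group, which is not conjugated and is the more electrophilic, leaves the conjugated acid free; no base is used so that the methylene does not move into conjugation, and any minor regioisomer is removed after step 4.

Step 4
Reactants: 6 2-methylidene-4-oxo-4-[(2E)-5-(4-methoxybenzyloxy)-3-methylpent-2-enyloxy]butanoic acid
Product: 7 1-tert-butyl 4-[(2E)-5-(4-methoxybenzyloxy)-3-methylpent-2-enyl] 2-methylidenebutanedioate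
Conditions: tBuOC(=NiPr)NHiPr, CH2Cl2, rt
Reagents that add atoms: O-tert-butyl-N,N'-diisopropylisourea CC(C)NC(=NC(C)C)OC(C)(C)C
Why: Neutral tert-butyl esterification through the protonated isourea; a tert-butyl ester is chosen over a methyl ester because it resists attack by the C6 alkoxide formed in step 9, which would otherwise close a five-membered lactone onto C15 and tie up O6.

Step 5
Reactants: 7 1-tert-butyl 4-[(2E)-5-(4-methoxybenzyloxy)-3-methylpent-2-enyl] 2-methylidenebutanedioate
Product: 9 (2R,3R)-2-(3-tert-butoxy-3-oxoprop-1-en-2-yl)-3-[2-(4-methoxybenzyloxy)ethyl]-3-methylpent-4-enoic acid, via boron ketene acetal 8 (not isolated)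
Conditions: (S,S)-[ArSO2N–CHPh–CHPh–NSO2Ar]BBr (Ar = 3,5-(CF3)2C6H3; made from the bis-sulfonamide and BBr3), iPr2NEt, CH2Cl2, −78 °C; then 4 °C; aq. work-up
Reagents that add atoms: none
Why: Enantioselective Ireland–Claisen rearrangement through a chiral boron enolate: soft enolisation at C5 (α to the allyl ester carbonyl and allylic) with the hindered amine in CH2Cl2 should give the Z(O)-ketene acetal 8, which rearranges through a chair with the C4 acrylate unit and the C9 arm equatorial and C14 axial, fixing C5 and C10 relative to each other as 5R,10R. The C2-symmetric sulfonamide groups on boron shield one face of the ketene acetal and so decide the absolute configuration.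

Step 6
Reactants: 9 (2R,3R)-2-(3-tert-butoxy-3-oxoprop-1-en-2-yl)-3-[2-(4-methoxybenzyloxy)ethyl]-3-methylpent-4-enoic acid
Product: 11 tert-butyl (3R,4R)-3-formyl-4-[2-(4-methoxybenzyloxy)ethyl]-4-methyl-2-methylidenehex-5-enoate, via acid chloride 10 (not isolated)
Conditions: Me2C=C(Cl)NMe2, CH2Cl2, 0 °C → rt; then LiAlH(OtBu)3, THF, −78 °C
Reagents that add atoms: none
Why: The chloro-enamine makes the acid chloride without releasing acid or needing base, and the hindered alkoxyaluminium hydride reduces an acid chloride to the aldehyde at −78 °C without touching the tert-butyl ester or the alkenes. The C6 carbon never becomes a free alcohol γ to the ester, and the C5 centre is not exposed to base.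

Step 7
Reactants: 12 prop-2-yn-1-ol
Product: 14 (2Z)-3-iodo-2-methylprop-2-en-1-ol, via chelated alkenylmagnesium alkoxide 13 (not isolated)
Conditions: MeMgBr, copper iodide CuI (cat.), THF/Et2O, −10 °C → rt; then I2, −78 °C → 0 °C
Reagents that add atoms: methylmagnesium bromide C[Mg]Br; iodine II
Why: Copper-catalysed anti-carbomagnesiation of the magnesium alkoxide puts methyl on the internal carbon and magnesium on the terminal carbon, cis to the CH2O group in a five-membered chelate; iodinolysis with retention gives the vinyl iodide with iodine cis to the hydroxymethyl group.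

Step 8
Reactants: 14 (2Z)-3-iodo-2-methylprop-2-en-1-ol
Product: 15 triethyl[(2Z)-3-iodo-2-methylprop-2-enyloxy]silane
Conditions: Et3SiCl, imidazole, CH2Cl2, 0 °C
Reagents that add atoms: chlorotriethylsilane CC[Si](Cl)(CC)CC
Why: Standard silylation of a primary alcohol; the triethylsilyl group on O12 is later removed together with the one on O6.

Step 9
Reactants: 11 tert-butyl (3R,4R)-3-formyl-4-[2-(4-methoxybenzyloxy)ethyl]-4-methyl-2-methylidenehex-5-enoate; 15 triethyl[(2Z)-3-iodo-2-methylprop-2-enyloxy]silane
Product: 17 tert-butyl (5R,6S,10R,7Z)-6-hydroxy-8-(4-methoxybenzyloxy)-12-(triethylsilyloxy)-7,8-seco-elema-1,3,7(11)-trien-15-oate, via alkenylchromium dichloride 16 (not isolated)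
Conditions: CrCl2, NiCl2 (cat.), DMSO, rt
Reagents that add atoms: none
Why: Nozaki–Hiyama–Kishi coupling: the alkenylchromium reagent formed from the iodide with retention of geometry adds to aldehydes only and is not basic, so the acrylate ester and the enolisable C5–H are left alone. C6 is set by Felkin–Anh addition, with the quaternary C10 anti to the incoming alkenyl group and the approach past H5, which puts O6 syn to C4 in the extended chain (6S).

Step 10
Reactants: 17 tert-butyl (5R,6S,10R,7Z)-6-hydroxy-8-(4-methoxybenzyloxy)-12-(triethylsilyloxy)-7,8-seco-elema-1,3,7(11)-trien-15-oate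
Product: 18 tert-butyl (5R,6S,10R,7Z)-8-(4-methoxybenzyloxy)-6,12-bis(triethylsilyloxy)-7,8-seco-elema-1,3,7(11)-trien-15-oate
Conditions: Et3SiOTf, 2,6-lutidine, CH2Cl2, −78 °C
Reagents that add atoms: triethylsilyl trifluoromethanesulfonate CC[Si](CC)(CC)OS(=O)(=O)C(F)(F)F
Why: The silyl triflate with a hindered pyridine base silylates the hindered secondary allylic alcohol at low temperature without ionising it.

Step 11
Reactants: 18 tert-butyl (5R,6S,10R,7Z)-8-(4-methoxybenzyloxy)-6,12-bis(triethylsilyloxy)-7,8-seco-elema-1,3,7(11)-trien-15-oate
Product: 19 tert-butyl (5R,6S,10R,7Z)-8-hydroxy-6,12-bis(triethylsilyloxy)-7,8-seco-elema-1,3,7(11)-trien-15-oate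
Conditions: DDQ, CH2Cl2/pH 7 buffer, 0 °C
Reagents that add atoms: none
Why: Oxidative cleavage of the 4-methoxybenzyl ether by hydride abstraction at the benzylic position and hydrolysis; the buffered conditions leave both triethylsilyl ethers and the alkenes untouched.

Step 12
Reactants: 19 tert-butyl (5R,6S,10R,7Z)-8-hydroxy-6,12-bis(triethylsilyloxy)-7,8-seco-elema-1,3,7(11)-trien-15-oate
Product: 20 tert-butyl (5R,6S,10R,7Z)-8-oxo-6,12-bis(triethylsilyloxy)-7,8-seco-elema-1,3,7(11)-trien-15-oate
Conditions: Dess–Martin periodinane, NaHCO3, CH2Cl2, 0 °C → rt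
Reagents that add atoms: none
Why: Buffered Dess–Martin oxidation of the primary alcohol to the C8 aldehyde; C9 has no stereocentre and C10 is quaternary, so nothing can epimerise or eliminate.

Step 13
Reactants: 20 tert-butyl (5R,6S,10R,7Z)-8-oxo-6,12-bis(triethylsilyloxy)-7,8-seco-elema-1,3,7(11)-trien-15-oate
Product: 21 tert-butyl (5R,6R,7R,8S,10R)-8-hydroxy-6,12-bis(triethylsilyloxy)elema-1,3,11(13)-trien-15-oate
Conditions: Me2AlCl (2 equiv), CH2Cl2, −78 °C → −40 °C
Reagents that add atoms: none
Why: Me2AlCl complexes the C8 aldehyde, and the activated carbonyl carbon bonds to C7, the nearer carbon of the (Z)-trisubstituted alkene, while the carbonyl oxygen takes a hydrogen from C13 in a concerted but asynchronous six-centre carbonyl-ene process that moves the double bond to C11=C13. The closest known reaction is the Lewis-acid-promoted cyclisation of citronellal-type aldehydes to trans-2-isopropenylcyclohexanols. The one ring formed, the cyclohexane C5–C10, closes in a 6-exo-trig mode with respect to the C7=C11 bond through a chair transition state. C7 is controlled by the substrate: the chair that keeps the C6 silyloxy group, the C5 acrylate unit and C14 equatorial (only the C10 vinyl is axial) presents one alkene face to C8, and the same arrangement turns H6 into the alkene plane toward the cis C12 silyloxymethyl group, so allylic 1,3-strain reinforces it. C8 is controlled by the preference of the aluminium-bound oxygen for the equatorial position of that chair, trans to the developing C11 unit. The site of hydrogen transfer follows from the alkene geometry, because the equatorial oxygen lies on the H7 side of C11, next to C13; the C12 silyloxymethyl group is therefore untouched and the exocyclic methylene of the later lactone forms directly. Chemoselectivity among the alkenes is secured by the ester, which makes C4=C3 too electron-poor to act as the ene donor, and by the C10 vinyl group being unable to reach C8 in a ring of sensible size; Me2AlCl also consumes the transferred proton as methane, so no protic acid is released toward the allylic silyl ethers.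

Step 14
Reactants: 21 tert-butyl (5R,6R,7R,8S,10R)-8-hydroxy-6,12-bis(triethylsilyloxy)elema-1,3,11(13)-trien-15-oate
Product: 22 (5R,6R,7R,8S,10R)-6,12-bis(triethylsilyloxy)elema-1,3,11(13)-triene-8,15-diol
Conditions: iBu2AlH (excess), CH2Cl2, −78 °C → 0 °C; aq. potassium sodium tartrate
Reagents that add atoms: none
Why: 1,2-Reduction of the acrylate ester to the 2-substituted allylic alcohol by the aluminium hydride; the free C8 hydroxyl only consumes one equivalent and the silyl ethers are inert.

Step 15
Reactants: 22 (5R,6R,7R,8S,10R)-6,12-bis(triethylsilyloxy)elema-1,3,11(13)-triene-8,15-diol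
Product: 23 (5R,6R,7R,8S,10R)-15-(tert-butyldiphenylsilyloxy)-6,12-bis(triethylsilyloxy)elema-1,3,11(13)-trien-8-ol
Conditions: tBuPh2SiCl, imidazole, CH2Cl2, 0 °C
Reagents that add atoms: tert-butyl(chloro)diphenylsilane CC(C)(C)[Si](Cl)(c1ccccc1)c2ccccc2
Why: The bulky chlorosilane silylates the primary allylic C15 hydroxyl much faster than the secondary ring hydroxyl at C8, and the resulting ether outlasts the later removal of the triethylsilyl groups.

Step 16
Reactants: 24 methyl (R)-3-hydroxy-2-methylpropanoate
Product: 25 methyl (R)-3-(tert-butyldiphenylsilyloxy)-2-methylpropanoate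
Conditions: tBuPh2SiCl, imidazole, DMF, rt
Reagents that add atoms: tert-butyl(chloro)diphenylsilane CC(C)(C)[Si](Cl)(c1ccccc1)c2ccccc2
Why: Standard silylation of the primary alcohol; the C2' centre is not involved.

Step 17
Reactants: 25 methyl (R)-3-(tert-butyldiphenylsilyloxy)-2-methylpropanoate
Product: 26 (R)-3-(tert-butyldiphenylsilyloxy)-2-methylpropanoic acid
Conditions: LiOH, THF/MeOH/H2O, 0 °C → rt; then 1 M HCl
Reagents that add atoms: lithium hydroxide [Li+].[OH-]
Why: Saponification of the methyl ester by acyl substitution at low temperature, under which the α-centre should not epimerise and the bulky silyl ether should not be eliminated.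

Step 18
Reactants: 23 (5R,6R,7R,8S,10R)-15-(tert-butyldiphenylsilyloxy)-6,12-bis(triethylsilyloxy)elema-1,3,11(13)-trien-8-ol; 26 (R)-3-(tert-butyldiphenylsilyloxy)-2-methylpropanoic acid
Product: 27 (5R,6R,7R,8S,10R)-15-(tert-butyldiphenylsilyloxy)-6,12-bis(triethylsilyloxy)elema-1,3,11(13)-trien-8-yl (R)-3-(tert-butyldiphenylsilyloxy)-2-methylpropanoate
Conditions: EDC·HCl, DMAP (cat.), CH2Cl2, 0 °C → rt
Reagents that add atoms: none
Why: Steglich esterification of the equatorial C8 hydroxyl; catalytic DMAP and low temperature limit epimerisation at C2'.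

Step 19
Reactants: 27 (5R,6R,7R,8S,10R)-15-(tert-butyldiphenylsilyloxy)-6,12-bis(triethylsilyloxy)elema-1,3,11(13)-trien-8-yl (R)-3-(tert-butyldiphenylsilyloxy)-2-methylpropanoate
Product: 28 (5R,6R,7S,8S,10R)-15-(tert-butyldiphenylsilyloxy)-6,12-dihydroxyelema-1,3,11(13)-trien-8-yl (R)-3-(tert-butyldiphenylsilyloxy)-2-methylpropanoate
Conditions: PPTS, MeOH/CH2Cl2, 0 °C → rt
Reagents that add atoms: none
Why: Acid-catalysed methanolysis removes triethylsilyl ethers far faster than tert-butyldiphenylsilyl ethers; O6 and O8 are both equatorial and too far apart for acyl migration under these mildly acidic conditions.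

Step 20
Reactants: 28 (5R,6R,7S,8S,10R)-15-(tert-butyldiphenylsilyloxy)-6,12-dihydroxyelema-1,3,11(13)-trien-8-yl (R)-3-(tert-butyldiphenylsilyloxy)-2-methylpropanoate
Product: 31 (5R,6R,7R,8S,10R)-15-(tert-butyldiphenylsilyloxy)-12-oxo-6,12-epoxyelema-1,3,11(13)-trien-8-yl (R)-3-(tert-butyldiphenylsilyloxy)-2-methylpropanoate, via hydroxy enal 29 (not isolated), via lactol 30 (not isolated)
Conditions: MnO2 (excess), CH2Cl2, rt
Reagents that add atoms: none
Why: Oxidative lactonisation of a 2-methylene-1,4-diol: MnO2 oxidises only the allylic primary alcohol at C12, the C6 hydroxyl adds to the enal to give the five-membered lactol, and this is oxidised on to the lactone. The C6 hydroxyl itself is not allylic and C15 is protected, so no other position reacts, and the trans ring fusion is already fixed by C6 and C7.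

Step 21
Reactants: 31 (5R,6R,7R,8S,10R)-15-(tert-butyldiphenylsilyloxy)-12-oxo-6,12-epoxyelema-1,3,11(13)-trien-8-yl (R)-3-(tert-butyldiphenylsilyloxy)-2-methylpropanoate
Product: 32 (5R,6R,7R,8S,10R)-15-hydroxy-12-oxo-6,12-epoxyelema-1,3,11(13)-trien-8-yl (R)-3-hydroxy-2-methylpropanoate
Conditions: HF·pyridine, pyridine/THF, 0 °C → rt
Reagents that add atoms: none
Why: Fluoride-mediated cleavage of both primary silyl ethers under buffered acidic conditions, which avoid the base-induced Michael addition, acyl migration and β-elimination that the methylene lactone and the β-hydroxy ester would suffer with basic fluoride sources.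

## Compound list

1 | but-3-yn-1-ol | C#CCCO | starting material
2 | 1-(but-3-yn-1-yloxymethyl)-4-methoxybenzene | C#CCCOCc1ccc(OC)cc1 | intermediate
3 | [(1E)-4-(4-methoxybenzyloxy)-2-methylbut-1-enyl]dimethylalane | COc1ccc(COCC/C(C)=C/[Al](C)C)cc1 | intermediate
4 | (2E)-5-(4-methoxybenzyloxy)-3-methylpent-2-en-1-ol | COc1ccc(COCC/C(C)=C/CO)cc1 | intermediate
5 | itaconic anhydride (3-methylideneoxolane-2,5-dione) | C=C1CC(=O)OC1=O | starting material
6 | 2-methylidene-4-oxo-4-[(2E)-5-(4-methoxybenzyloxy)-3-methylpent-2-enyloxy]butanoic acid | COc1ccc(COCC/C(C)=C/COC(=O)CC(=C)C(=O)O)cc1 | intermediate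
7 | 1-tert-butyl 4-[(2E)-5-(4-methoxybenzyloxy)-3-methylpent-2-enyl] 2-methylidenebutanedioate | COc1ccc(COCC/C(C)=C/COC(=O)CC(=C)C(=O)OC(C)(C)C)cc1 | intermediate
8 | Z(O)-boron ketene acetal of 7 with the (S,S)-1,3-bis[3,5-bis(trifluoromethyl)phenylsulfonyl]-4,5-diphenyl-1,3,2-diazaborolidin-2-yl group on oxygen | COc1ccc(COCC/C(C)=C/CO/C(OB2N(S(=O)(=O)c3cc(cc(c3)C(F)(F)F)C(F)(F)F)[C@@H](c4ccccc4)[C@H](c5ccccc5)N2S(=O)(=O)c6cc(cc(c6)C(F)(F)F)C(F)(F)F)=C/C(=C)C(=O)OC(C)(C)C)cc1 | intermediate
9 | (2R,3R)-2-(3-tert-butoxy-3-oxoprop-1-en-2-yl)-3-[2-(4-methoxybenzyloxy)ethyl]-3-methylpent-4-enoic acid (5R,10R) | COc1ccc(COCC[C@](C)(C=C)[C@H](C(=C)C(=O)OC(C)(C)C)C(=O)O)cc1 | intermediate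
10 | acid chloride of 9 | COc1ccc(COCC[C@](C)(C=C)[C@H](C(=C)C(=O)OC(C)(C)C)C(=O)Cl)cc1 | intermediate
11 | tert-butyl (3R,4R)-3-formyl-4-[2-(4-methoxybenzyloxy)ethyl]-4-methyl-2-methylidenehex-5-enoate (5R,10R) | COc1ccc(COCC[C@](C)(C=C)[C@H](C(=C)C(=O)OC(C)(C)C)C=O)cc1 | intermediate
12 | prop-2-yn-1-ol | C#CCO | starting material
13 | bromomagnesium (2Z)-3-(bromomagnesio)-2-methylprop-2-en-1-olate | Br[Mg]OC/C(C)=C\[Mg]Br | intermediate
14 | (2Z)-3-iodo-2-methylprop-2-en-1-ol | OC/C(C)=C\I | intermediate
15 | triethyl[(2Z)-3-iodo-2-methylprop-2-enyloxy]silane | CC[Si](CC)(CC)OC/C(C)=C\I | intermediate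
16 | dichloro[(1Z)-2-methyl-3-(triethylsilyloxy)prop-1-enyl]chromium | CC[Si](CC)(CC)OC/C(C)=C\[Cr](Cl)Cl | intermediate
17 | tert-butyl (5R,6S,10R,7Z)-6-hydroxy-8-(4-methoxybenzyloxy)-12-(triethylsilyloxy)-7,8-seco-elema-1,3,7(11)-trien-15-oate | COc1ccc(COCC[C@](C)(C=C)[C@H](C(=C)C(=O)OC(C)(C)C)[C@@H](O)/C=C(/C)CO[Si](CC)(CC)CC)cc1 | intermediate
18 | tert-butyl (5R,6S,10R,7Z)-8-(4-methoxybenzyloxy)-6,12-bis(triethylsilyloxy)-7,8-seco-elema-1,3,7(11)-trien-15-oate | COc1ccc(COCC[C@](C)(C=C)[C@H](C(=C)C(=O)OC(C)(C)C)[C@@H](O[Si](CC)(CC)CC)/C=C(/C)CO[Si](CC)(CC)CC)cc1 | intermediate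
19 | tert-butyl (5R,6S,10R,7Z)-8-hydroxy-6,12-bis(triethylsilyloxy)-7,8-seco-elema-1,3,7(11)-trien-15-oate | OCC[C@](C)(C=C)[C@H](C(=C)C(=O)OC(C)(C)C)[C@@H](O[Si](CC)(CC)CC)/C=C(/C)CO[Si](CC)(CC)CC | intermediate
20 | tert-butyl (5R,6S,10R,7Z)-8-oxo-6,12-bis(triethylsilyloxy)-7,8-seco-elema-1,3,7(11)-trien-15-oate | O=CC[C@](C)(C=C)[C@H](C(=C)C(=O)OC(C)(C)C)[C@@H](O[Si](CC)(CC)CC)/C=C(/C)CO[Si](CC)(CC)CC | intermediate
21 | tert-butyl (5R,6R,7R,8S,10R)-8-hydroxy-6,12-bis(triethylsilyloxy)elema-1,3,11(13)-trien-15-oate | C=C[C@@]1(C)C[C@H](O)[C@@H](C(=C)CO[Si](CC)(CC)CC)[C@H](O[Si](CC)(CC)CC)[C@H]1C(=C)C(=O)OC(C)(C)C | intermediate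
22 | (5R,6R,7R,8S,10R)-6,12-bis(triethylsilyloxy)elema-1,3,11(13)-triene-8,15-diol | C=C[C@@]1(C)C[C@H](O)[C@@H](C(=C)CO[Si](CC)(CC)CC)[C@H](O[Si](CC)(CC)CC)[C@H]1C(=C)CO | intermediate
23 | (5R,6R,7R,8S,10R)-15-(tert-butyldiphenylsilyloxy)-6,12-bis(triethylsilyloxy)elema-1,3,11(13)-trien-8-ol | C=C[C@@]1(C)C[C@H](O)[C@@H](C(=C)CO[Si](CC)(CC)CC)[C@H](O[Si](CC)(CC)CC)[C@H]1C(=C)CO[Si](c2ccccc2)(c3ccccc3)C(C)(C)C | intermediate
24 | methyl (R)-3-hydroxy-2-methylpropanoate | COC(=O)[C@H](C)CO | starting material
25 | methyl (R)-3-(tert-butyldiphenylsilyloxy)-2-methylpropanoate | COC(=O)[C@H](C)CO[Si](c1ccccc1)(c2ccccc2)C(C)(C)C | intermediate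
26 | (R)-3-(tert-butyldiphenylsilyloxy)-2-methylpropanoic acid | OC(=O)[C@H](C)CO[Si](c1ccccc1)(c2ccccc2)C(C)(C)C | intermediate
27 | (5R,6R,7R,8S,10R)-15-(tert-butyldiphenylsilyloxy)-6,12-bis(triethylsilyloxy)elema-1,3,11(13)-trien-8-yl (R)-3-(tert-butyldiphenylsilyloxy)-2-methylpropanoate | C=C[C@@]1(C)C[C@H](OC(=O)[C@H](C)CO[Si](c2ccccc2)(c3ccccc3)C(C)(C)C)[C@@H](C(=C)CO[Si](CC)(CC)CC)[C@H](O[Si](CC)(CC)CC)[C@H]1C(=C)CO[Si](c4ccccc4)(c5ccccc5)C(C)(C)C | intermediate
28 | (5R,6R,7S,8S,10R)-15-(tert-butyldiphenylsilyloxy)-6,12-dihydroxyelema-1,3,11(13)-trien-8-yl (R)-3-(tert-butyldiphenylsilyloxy)-2-methylpropanoate | C=C[C@@]1(C)C[C@H](OC(=O)[C@H](C)CO[Si](c2ccccc2)(c3ccccc3)C(C)(C)C)[C@@H](C(=C)CO)[C@H](O)[C@H]1C(=C)CO[Si](c4ccccc4)(c5ccccc5)C(C)(C)C | intermediate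
29 | 12-aldehyde of 28 (6-hydroxy-12-oxo compound) | C=C[C@@]1(C)C[C@H](OC(=O)[C@H](C)CO[Si](c2ccccc2)(c3ccccc3)C(C)(C)C)[C@@H](C(=C)C=O)[C@H](O)[C@H]1C(=C)CO[Si](c4ccccc4)(c5ccccc5)C(C)(C)C | intermediate
30 | 6,12-lactol of 29 (12-hydroxy-6,12-epoxy compound, C12 configuration undefined) | C=C[C@@]1(C)C[C@H](OC(=O)[C@H](C)CO[Si](c3ccccc3)(c4ccccc4)C(C)(C)C)[C@H]2C(=C)C(O)O[C@@H]2[C@H]1C(=C)CO[Si](c5ccccc5)(c6ccccc6)C(C)(C)C | intermediate
31 | (5R,6R,7R,8S,10R)-15-(tert-butyldiphenylsilyloxy)-12-oxo-6,12-epoxyelema-1,3,11(13)-trien-8-yl (R)-3-(tert-butyldiphenylsilyloxy)-2-methylpropanoate | C=C[C@@]1(C)C[C@H](OC(=O)[C@H](C)CO[Si](c3ccccc3)(c4ccccc4)C(C)(C)C)[C@H]2C(=C)C(=O)O[C@@H]2[C@H]1C(=C)CO[Si](c5ccccc5)(c6ccccc6)C(C)(C)C | intermediate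
32 | (5R,6R,7R,8S,10R)-15-hydroxy-12-oxo-6,12-epoxyelema-1,3,11(13)-trien-8-yl (R)-3-hydroxy-2-methylpropanoate | C=C[C@@]1(C)C[C@H](OC(=O)[C@H](C)CO)[C@H]2C(=C)C(=O)O[C@@H]2[C@H]1C(=C)CO | target

## Step count and least certain steps

Total: 21 steps. Longest linear sequence: 17 steps (steps 1–6, 9–15 and 18–21, from 1 to 32).

**Step 13 (key step).** The C7=C11 alkene carries silyloxy groups on both allylic carbons, which lowers its nucleophilicity. Ring closure may then be slow enough for methyl transfer from aluminium to the aldehyde, chloride capture of the developing cation, or ionisation of the allylic C6 silyl ether to compete. A fallback keeps the C7–C8 closure but replaces the C13 hydrogen by a silyl group, which makes the alkene far more nucleophilic and removes the need for a hydrogen shift. It sets out from 11 and 12 and returns at 21. Carbomagnesiation of 12 with Me3SiCH2MgCl and CuI followed by iodination, as in step 7, gives (2E)-3-iodo-2-[(trimethylsilyl)methyl]prop-2-en-1-ol F1, and silylation as in step 8 gives its triethylsilyl ether F2. Coupling of F2 with 11 under the conditions of step 9 gives the allylic alcohol F3, the 13-trimethylsilyl analogue of 17. Silylation as in step 10 gives the bis(triethylsilyl) ether F4, removal of the benzylic ether as in step 11 gives the primary alcohol F5, and oxidation as in step 12 gives the allylsilane aldehyde F6. Treatment of F6 with BF3·OEt2 in CH2Cl2 at −78 °C (Hosomi–Sakurai cyclisation) should close the ring through the same chair and give 21 with loss of the trimethylsilyl group.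

**Step 5.** Three things may go wrong. The dienolate may form with the other geometry, which would give the C10 epimer. Face selection by the boron ligands may be weak or opposite on this ester. The boron bromide may also attack the benzylic ether or the tert-butyl ester. The fallback inverts both the alkene and the enolate geometry, so that the relative configuration no longer depends on forming the Z(O)-enolate. It sets out from 2 and returns at 9. Deprotonation of 2 with n-BuLi and trapping with methyl chloroformate gives methyl 5-(4-methoxybenzyloxy)pent-2-ynoate F7. Syn addition of Me2CuLi at −78 °C gives methyl (2Z)-5-(4-methoxybenzyloxy)-3-methylpent-2-enoate F8, and reduction with iBu2AlH gives (2Z)-5-(4-methoxybenzyloxy)-3-methylpent-2-en-1-ol F9. Acylation with 5 as in step 3 gives the half ester F10 and esterification as in step 4 gives the (Z)-allylic diester F11. F11 is rearranged with the diazaborolidine bromide and Et3N in toluene/hexane, conditions that favour the E(O)-enolate; the chair then has the C4 unit and the C9 arm axial and C14 equatorial and leads to the same relative configuration in 9, with the enantiomer of the boron reagent chosen accordingly.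

**Step 9.** Facial selectivity may be poor if the acrylate unit, and not the quaternary carbon, takes the position anti to the nucleophile. C5 of 11 may also epimerise by enolisation in the presence of the Lewis acidic chromium salts. The fallback replaces substrate control by reagent control; it sets out from 17 (as its mixture with the C6 epimer) and returns to 17. Oxidation of the mixture with Dess–Martin periodinane gives the cross-conjugated dienone F12. Corey–Bakshi–Shibata reduction with the (S)-methyl-oxazaborolidine and catecholborane at −78 °C, in which the alkenyl residue acts as the larger group, should deliver hydride to the face that gives the 6S alcohol 17.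

**Step 6.** The hydride may over-reduce the product, and the C5 configuration may be lost through ketene formation from 10 or enolisation of 11. The fallback goes through the alcohol oxidation level; it sets out from 9 and returns at 11. Activation of 9 with isobutyl chloroformate and N-methylmorpholine gives the mixed anhydride F13. Reduction with NaBH4 in THF/water at 0 °C gives the primary alcohol F14, which the tert-butyl ester protects from lactonisation. Buffered Dess–Martin oxidation of F14 gives 11.

## Further compounds

F1 | step 13 | (2E)-3-iodo-2-[(trimethylsilyl)methyl]prop-2-en-1-ol | OC/C(C[Si](C)(C)C)=C\I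
F2 | step 13 | triethyl{(2E)-3-iodo-2-[(trimethylsilyl)methyl]prop-2-enyloxy}silane | CC[Si](CC)(CC)OC/C(C[Si](C)(C)C)=C\I
F3 | step 13 | tert-butyl (5R,6S,10R,7E)-6-hydroxy-8-(4-methoxybenzyloxy)-12-(triethylsilyloxy)-13-(trimethylsilyl)-7,8-seco-elema-1,3,7(11)-trien-15-oate | COc1ccc(COCC[C@](C)(C=C)[C@H](C(=C)C(=O)OC(C)(C)C)[C@@H](O)/C=C(/C[Si](C)(C)C)CO[Si](CC)(CC)CC)cc1
F4 | step 13 | 6-O-triethylsilyl ether of F3 | COc1ccc(COCC[C@](C)(C=C)[C@H](C(=C)C(=O)OC(C)(C)C)[C@@H](O[Si](CC)(CC)CC)/C=C(/C[Si](C)(C)C)CO[Si](CC)(CC)CC)cc1
F5 | step 13 | 8-hydroxy compound from F4 | OCC[C@](C)(C=C)[C@H](C(=C)C(=O)OC(C)(C)C)[C@@H](O[Si](CC)(CC)CC)/C=C(/C[Si](C)(C)C)CO[Si](CC)(CC)CC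
F6 | step 13 | 8-oxo allylsilane from F5 | O=CC[C@](C)(C=C)[C@H](C(=C)C(=O)OC(C)(C)C)[C@@H](O[Si](CC)(CC)CC)/C=C(/C[Si](C)(C)C)CO[Si](CC)(CC)CC
F7 | step 5 | methyl 5-(4-methoxybenzyloxy)pent-2-ynoate | COC(=O)C#CCCOCc1ccc(OC)cc1
F8 | step 5 | methyl (2Z)-5-(4-methoxybenzyloxy)-3-methylpent-2-enoate | COC(=O)/C=C(/C)CCOCc1ccc(OC)cc1
F9 | step 5 | (2Z)-5-(4-methoxybenzyloxy)-3-methylpent-2-en-1-ol | OC/C=C(/C)CCOCc1ccc(OC)cc1
F10 | step 5 | 2-methylidene-4-oxo-4-[(2Z)-5-(4-methoxybenzyloxy)-3-methylpent-2-enyloxy]butanoic acid | OC(=O)C(=C)CC(=O)OC/C=C(/C)CCOCc1ccc(OC)cc1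
F11 | step 5 | 1-tert-butyl 4-[(2Z)-5-(4-methoxybenzyloxy)-3-methylpent-2-enyl] 2-methylidenebutanedioate | CC(C)(C)OC(=O)C(=C)CC(=O)OC/C=C(/C)CCOCc1ccc(OC)cc1
F12 | step 9 | tert-butyl (5R,10R,7Z)-8-(4-methoxybenzyloxy)-6-oxo-12-(triethylsilyloxy)-7,8-seco-elema-1,3,7(11)-trien-15-oate | COc1ccc(COCC[C@](C)(C=C)[C@H](C(=C)C(=O)OC(C)(C)C)C(=O)/C=C(/C)CO[Si](CC)(CC)CC)cc1
F13 | step 6 | mixed isobutyl carbonic anhydride of 9 | COc1ccc(COCC[C@](C)(C=C)[C@H](C(=C)C(=O)OC(C)(C)C)C(=O)OC(=O)OCC(C)C)cc1
F14 | step 6 | tert-butyl (3R,4R)-3-(hydroxymethyl)-4-[2-(4-methoxybenzyloxy)ethyl]-4-methyl-2-methylidenehex-5-enoate | COc1ccc(COCC[C@](C)(C=C)[C@H](C(=C)C(=O)OC(C)(C)C)CO)cc1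
A1 | alternative 1 | (S)-5-(tert-butyldimethylsilyloxy)-3-methylcyclohex-2-en-1-one | CC1=CC(=O)C[C@@H](O[Si](C)(C)C(C)(C)C)C1
A2 | alternative 1 | tert-butyl(diphenyl)(prop-2-yn-1-yloxy)silane | C#CCO[Si](c1ccccc1)(c2ccccc2)C(C)(C)C
A3 | alternative 1 | cis-fused bicyclo[4.2.0]oct-7-en-2-one photoadduct | C[C@@]12C=C(CO[Si](c3ccccc3)(c4ccccc4)C(C)(C)C)[C@@H]1C(=O)C[C@@H](O[Si](C)(C)C(C)(C)C)C2
A4 | alternative 2 | acyclic C6 aldehyde with methyl (Z)-2-(bromomethyl)enoate at C7=C11, 8-O-(4-methoxybenzyl) and 15-O-silyl groups | C=C[C@@](C)(C[C@H](OCc1ccc(OC)cc1)/C=C(\CBr)C(=O)OC)[C@@H](C=O)C(=C)CO[Si](C)(C)C(C)(C)C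
A5 | alternative 2 | 8-O-(4-methoxybenzyl) 15-O-silyl elemanolide core | C=C[C@@]1(C)C[C@H](OCc3ccc(OC)cc3)[C@H]2C(=C)C(=O)O[C@@H]2[C@H]1C(=C)CO[Si](C)(C)C(C)(C)C
A6 | alternative 3 | lactone with a divinyl methyl carbon at C10 and a silyl enol ether at C8 | C=CC(C)(C=C)[C@H](C(=C)CO[Si](c1ccccc1)(c2ccccc2)C(C)(C)C)[C@H]3OC(=O)C[C@@H]3C(=C)O[Si](C)(C)C(C)(C)C
A7 | alternative 3 | lactone-fused cyclohexenyl silyl enol ether | C=C[C@@]1(C)C=C(O[Si](C)(C)C(C)(C)C)[C@H]2CC(=O)O[C@@H]2[C@H]1C(=C)CO[Si](c3ccccc3)(c4ccccc4)C(C)(C)C
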